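Whatever happens in these flasks, left-handed substrate, right-handed substrate and the two products add up to what was charged, and the free catalyst comes out of each turnover as it went in, so a product reading is a count of turnovers. I had to decide whether the next flask, stopped after 2.5 h, could stay at 10 µM of free catalyst and 0.27 mM of racemization catalyst.

the same everywhere: left-handed substrate 10 mM; right-handed substrate 10 mM; free catalyst 10 µM; added ligand 0.32 mM

| flask | partner | racemization catalyst | remark | time |
|---|---|---|---|---|
| zeta | 20 mM | 0.14 mM | run made earlier |  |
| theta | 20 mM | 0.54 mM | run made earlier |  |
| flask | 20.0 mM | 0.27 mM |  | 2.5 h |

| run | time / h | left-handed product / % | right-handed product / % |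
|---|---|---|---|
| zeta | 0.200 | 16.6 | 0 |
| zeta | 0.667 | 36.1 | 2.2 |
| zeta | 1.00 | 45.1 | 2.2 |
| zeta | 1.50 | 55.5 | 2.6 |
| zeta | 2.50 | 67.3 | 3.9 |
| zeta | 3.00 | 69.4 | 3.0 |
| theta | 0.250 | 19.6 | 2.6 |
| theta | 0.417 | 28.1 | 1.0 |
| theta | 0.667 | 37.4 | 1.5 |
| theta | 1.00 | 46.9 | 1.0 |
| theta | 2.00 | 64.8 | 2.9 |
| theta | 3.00 | 72.4 | 2.8 |

(readings scatter by 1 percentage point)

- free catalyst is single-handed; left-handed substrate and right-handed substrate are mirror images of each other, charged as a racemate, each of them at the stated concentration
- reactions considered so far: partner + free catalyst + left-handed substrate -> free catalyst + left-handed product; partner + free catalyst + right-handed substrate -> free catalyst + right-handed product; left-handed substrate + racemization catalyst <-> right-handed substrate + racemization catalyst; racemization catalyst + added ligand <-> idle complex; partner <-> dormant form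
- an excess is the difference of the two amounts in percent of their sum
- an excess is below zero if the other one leads

* left-handed product and right-handed product together, in percent of the left-handed substrate and right-handed substrate charged together, at 2.5 h
* excess of left-handed product over right-handed product in the product at 2.5 h
* whether the exchange between left-handed substrate and right-handed substrate keeps pace with the reaction: how far the product's excess at 2.5 h gets from its value without exchange to its value with instant exchange (above 80 % keeps pace, below 20 % hardly takes part, else lags behind)

The two products stood at 72.4 % after 3.00 h in the zeta run and at 75.2 % after 3.00 h in the theta run. Left-handed substrate was half of the zeta charge, yet left-handed product reached 69.4 % there, so right-handed substrate had been feeding it.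

Partner, its dormant form counted, equalled the two substrates together and falls with them one for one. I took left-handed substrate to stay a steady share of what remains and the rate to follow the free catalyst. Then w, the reacted share over the unreacted share, equals T·c·t/S, with c the free catalyst, t the time, S the two substrates charged and T a constant to be read from the runs.

The readings give T as 1750 h⁻¹ in the zeta run and 2020 h⁻¹ in the theta run: racemization catalyst rose 3.86-fold, T 1.15-fold. Their mean, 1890 h⁻¹, is the T I carried forward, an apparent turnover frequency: turnovers per catalyst and hour as read from the last reading of each run.

For the flask, w is 2.36, so 70.2 % should react, and I left both catalysts as they were. My reckoning gives no excess.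

The forecast gave 71 % (68.5 % to 73.5 %), an excess of 92 % (89.5 % to 94 %) and an exchange that keeps pace, saying “racemization isn't limiting even with ligand in excess”. Its yield is higher than mine.

The flask gave 70.2 % of product and an excess of 93.5 %. The exchange keeps pace, 90 % of the way from the excess without exchange to that with instant exchange.

    partner + free catalyst + left-handed substrate → free catalyst + left-handed product (k = 4940 M⁻² s⁻¹)
    partner + free catalyst + right-handed substrate → free catalyst + right-handed product (k = 138 M⁻² s⁻¹)
    left-handed substrate + racemization catalyst ⇌ right-handed substrate + racemization catalyst, rate k3*[racemization catalyst]*[left-handed substrate] forward; the back reaction follows from the equilibrium constant (k = 3.24 M⁻¹ s⁻¹)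
    racemization catalyst + added ligand ⇌ idle complex (K = 510 M⁻¹, k = 5.38 M⁻¹ s⁻¹)
    partner ⇌ dormant form (K = 0.782, k = 0.00821 s⁻¹)

A neighbouring flask held 0.0040 mM of free catalyst, the rest as in the recipe. The same T gives w of 0.943 there, so 48.5 % should have reacted; that flask gave 49.6 %, with an excess of 94.0 %. Each catalyst in it made 2480 turnovers, more than the 1400 in the recipe flask. After 2.5 h, that neighbouring flask still held 24.3 % as left-handed substrate and 26.2 % as right-handed substrate.

All runs are simulated with constants of no real substance; noise was put on by code.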